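**Plan**

- Retrosynthetic cuts: the five O–benzyl bonds (protection), both aryl–C(=O) bonds (one bis-Weinreb amide plus one aryllithium), C5–CH2 (Negishi), O1–C7a (copper aryl ether closure), and C2–C3 (acylation of an arylacetate enolate).
- Enabling feature: in the dihydrofuran ring (O1, C2, C3, C3a, C7a), O1–C7a is the one bond that ends at neither C2 nor C3. If it is made last, both stereocentres can be set on an open-chain α-aryl β-hydroxy ester in which C3 is still an epimerisable α-carbonyl carbon.
- Forward order: C2–C3 by Claisen acylation, C2 carbinol by transfer hydrogenation, the only new ring (dihydrofuran) by O1–C7a closure, the C5 chain, both aryl ketones in one operation, then debenzylation.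
- Stereochemistry: C2 (S) comes from catalyst control in the Ru/(S,S)-TsDPEN reduction. C3 (S) comes from the dynamic kinetic resolution (syn) and, independently, from the thermodynamic 2,3-trans preference of the α-carbonyl centre.

Key step: step 4

Remark: the reduction in step 3 is assumed to favour the syn (2S,3S) isomer; a lower syn/anti ratio is tolerable because C3 can be equilibrated to trans by base after ring closure. Compounds 3, 7 (0.5 M in THF) and 10 are taken as catalogue compounds.

**Route**

Step 1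
Reactants: 1 2-(2-bromo-5-chlorophenyl)acetic acid
Product: 2 methyl 2-(2-bromo-5-chlorophenyl)acetate
Conditions: MeOH, H2SO4 (cat.), reflux
Reagents that add atoms: methanol, CO
Why: Fischer esterification in excess methanol should convert the acid cleanly into its methyl ester, and neither aryl halide reacts under acid catalysis.

Step 2
Reactants: 2 methyl 2-(2-bromo-5-chlorophenyl)acetate; 3 4-(benzyloxy)benzoyl chloride
Product: 4 methyl 3-[4-(benzyloxy)phenyl]-2-(2-bromo-5-chlorophenyl)-3-oxopropanoate (racemic, labile at C2)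
Conditions: LiHMDS (2.2 equiv), THF, −78 °C; then 3, −78 → −20 °C; 1 M HCl
Reagents that add atoms: none
Why: Crossed Claisen-type C-acylation of the lithium ester enolate by the aroyl chloride, in which the second equivalent of base stores the more acidic β-keto ester as its enolate and so prevents a second acylation; the new α-centre is racemic and labile, as step 3 requires.

Step 3
Reactants: 4 methyl 3-[4-(benzyloxy)phenyl]-2-(2-bromo-5-chlorophenyl)-3-oxopropanoate
Product: 5 methyl (2S,3S)-3-[4-(benzyloxy)phenyl]-2-(2-bromo-5-chlorophenyl)-3-hydroxypropanoate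
Conditions: RuCl[(S,S)-TsDPEN](p-cymene) (2 mol %), HCO2H/Et3N (5:2), DMF, 35 °C
Reagents that add atoms: none
Why: Noyori-type asymmetric transfer hydrogenation with dynamic kinetic resolution, in which Et3N racemises the doubly activated α-C–H through the enol faster than reduction, the (S,S)-TsDPEN–Ru hydride reduces the aryl ketone in its usual sense (aryl group in the CH/π pocket) to set 3S, and Felkin-type hydride delivery anti to the bulky 2-bromoaryl group on the faster-reacting enantiomer should set 2S (syn).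

Step 4
Reactants: 5 methyl (2S,3S)-3-[4-(benzyloxy)phenyl]-2-(2-bromo-5-chlorophenyl)-3-hydroxypropanoate
Product: 6 methyl (2S,3S)-2-[4-(benzyloxy)phenyl]-5-chloro-2,3-dihydro-1-benzofuran-3-carboxylate (2,3-trans)
Conditions: CuI (10 mol %), 3,4,7,8-tetramethyl-1,10-phenanthroline (20 mol %), Cs2CO3 (1.5 equiv), toluene, 80 °C, argon
Reagents that add atoms: none
Why: The carbonate generates the secondary benzylic alkoxide, which binds phenanthroline-ligated Cu(I); the metal inserts into the neighbouring C–Br bond and C–O reductive elimination from the six-membered cupracycle forms O1–C7a, an intramolecular Ullmann-type etherification. The closest known reaction type is the copper-catalysed cyclisation of 2-(2-bromoaryl)ethanols to 2,3-dihydrobenzofurans. The dihydrofuran ring closes in a 5-exo sense, oxygen attacking the ipso carbon with the C–Br bond outside the new ring. No stereocentre is created: the carbinol C–O bond is never broken, so C2 keeps the S configuration from step 3, and the 2,3-trans relationship follows from the syn precursor and is also the thermodynamic one, because the carbonate can equilibrate the ester-bearing C3 (ring-opening β-elimination from the C3 enolate is the reverse of a 5-endo closure and should be slow). The step needs C–Br over C–Cl selectivity and must avoid retro-aldol cleavage and dehydration; Cu(I) does not insert into aryl chlorides at 80 °C, the alkoxide is held ortho to bromine, and a sparingly soluble carbonate in toluene keeps the free alkoxide concentration low.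

Step 5
Reactants: 6 methyl (2S,3S)-2-[4-(benzyloxy)phenyl]-5-chloro-2,3-dihydro-1-benzofuran-3-carboxylate; 7 (3-ethoxy-3-oxopropyl)zinc bromide
Product: 8 methyl (2S,3S)-2-[4-(benzyloxy)phenyl]-5-(3-ethoxy-3-oxopropyl)-2,3-dihydro-1-benzofuran-3-carboxylate
Conditions: Pd-PEPPSI-IPr (3 mol %), LiBr, THF/NMP 2:1, 25 → 60 °C
Reagents that add atoms: none
Why: Negishi sp2–sp3 cross-coupling, in which the bulky NHC–Pd(0) catalyst inserts into the electron-rich C5–Cl bond, the ester-stabilised zinc homoenolate transmetalates and reductive elimination should outrun β-hydride elimination, while the non-basic organozinc leaves the C3 ester and its acidic C–H untouched.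

Step 6
Reactants: 8 methyl (2S,3S)-2-[4-(benzyloxy)phenyl]-5-(3-ethoxy-3-oxopropyl)-2,3-dihydro-1-benzofuran-3-carboxylate
Product: 9 (2S,3S)-2-[4-(benzyloxy)phenyl]-N-methoxy-5-{3-[methoxy(methyl)amino]-3-oxopropyl}-N-methyl-2,3-dihydro-1-benzofuran-3-carboxamide
Conditions: MeNH(OMe)·HCl (6 equiv), AlMe3 (6 equiv), CH2Cl2, 0 → 40 °C; aq. Rochelle salt
Reagents that add atoms: N,O-dimethylhydroxylamine hydrochloride, Cl.CNOC
Why: Weinreb aminolysis of both esters by the aluminium amide formed from AlMe3 and the amine salt (direct ester-to-Weinreb-amide conversion); the reagent is only weakly basic and tolerates benzylic ethers, and any epimerisation at C3 would return to the stable trans arrangement.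

Step 7
Reactants: 10 4-bromobenzene-1,3-diol
Product: 11 2,4-bis(benzyloxy)-1-bromobenzene
Conditions: BnBr (2.2 equiv), K2CO3, DMF, 60 °C
Reagents that add atoms: benzyl bromide, BrCc1ccccc1
Why: Williamson ether synthesis, both phenoxides being benzylated by SN2 displacement on benzyl bromide.

Step 8
Reactants: 9 (2S,3S)-2-[4-(benzyloxy)phenyl]-N-methoxy-5-{3-[methoxy(methyl)amino]-3-oxopropyl}-N-methyl-2,3-dihydro-1-benzofuran-3-carboxamide; 11 2,4-bis(benzyloxy)-1-bromobenzene
Product: 13 [2,4-bis(benzyloxy)phenyl][(2S,3S)-2-[4-(benzyloxy)phenyl]-5-{3-[2,4-bis(benzyloxy)phenyl]-3-oxopropyl}-2,3-dihydro-1-benzofuran-3-yl]methanone, via 2,4-bis(benzyloxy)phenyllithium 12 (not isolated)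
Conditions: 11 (3.0 equiv), n-BuLi (2.9 equiv), THF, −78 °C; then 9, −78 → −40 °C; sat. aq. NH4Cl
Reagents that add atoms: none
Why: Bromine–lithium exchange followed by a double Weinreb ketone synthesis, in which the aryllithium adds once to each N-methoxy-N-methylamide and the chelated tetrahedral lithium adducts persist until the quench, so neither ketone is attacked twice; C2 is untouched and C3, if deprotonated at all, should return to the more stable trans arrangement.

Step 9
Reactants: 13 [2,4-bis(benzyloxy)phenyl][(2S,3S)-2-[4-(benzyloxy)phenyl]-5-{3-[2,4-bis(benzyloxy)phenyl]-3-oxopropyl}-2,3-dihydro-1-benzofuran-3-yl]methanone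
Product: 14 1-(2,4-dihydroxyphenyl)-3-[(2S,3S)-3-(2,4-dihydroxybenzoyl)-2-(4-hydroxyphenyl)-2,3-dihydro-1-benzofuran-5-yl]propan-1-one
Conditions: H2 (1 atm), 10% Pd/C, EtOAc/MeOH, rt; stopped once debenzylation is complete
Reagents that add atoms: none
Why: Catalytic hydrogenolysis of the five benzyl aryl ethers under neutral conditions, where O-benzyl cleavage should be much faster than hydrogenolysis of the hindered cyclic C2–O1 bond or reduction of the hydrogen-bonded 2-hydroxyaryl ketones; no stereocentre is touched.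

**Compound list**

1 | 2-(2-bromo-5-chlorophenyl)acetic acid | OC(=O)Cc1cc(Cl)ccc1Br | starting material
2 | methyl 2-(2-bromo-5-chlorophenyl)acetate | COC(=O)Cc1cc(Cl)ccc1Br | intermediate
3 | 4-(benzyloxy)benzoyl chloride | O=C(Cl)c1ccc(OCc2ccccc2)cc1 | starting material
4 | methyl 3-[4-(benzyloxy)phenyl]-2-(2-bromo-5-chlorophenyl)-3-oxopropanoate (racemic) | COC(=O)C(c1cc(Cl)ccc1Br)C(=O)c1ccc(OCc2ccccc2)cc1 | intermediate
5 | methyl (2S,3S)-3-[4-(benzyloxy)phenyl]-2-(2-bromo-5-chlorophenyl)-3-hydroxypropanoate | Clc1ccc(Br)c(c1)[C@H](C(=O)OC)[C@@H](c1ccc(OCc2ccccc2)cc1)O | intermediate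
6 | methyl (2S,3S)-2-[4-(benzyloxy)phenyl]-5-chloro-2,3-dihydro-1-benzofuran-3-carboxylate | Clc1ccc2c(c1)[C@H](C(=O)OC)[C@@H](c1ccc(OCc3ccccc3)cc1)O2 | intermediate
7 | (3-ethoxy-3-oxopropyl)zinc bromide | CCOC(=O)CC[Zn]Br | starting material
8 | methyl (2S,3S)-2-[4-(benzyloxy)phenyl]-5-(3-ethoxy-3-oxopropyl)-2,3-dihydro-1-benzofuran-3-carboxylate | CCOC(=O)CCc1ccc2c(c1)[C@H](C(=O)OC)[C@@H](c1ccc(OCc3ccccc3)cc1)O2 | intermediate
9 | (2S,3S)-2-[4-(benzyloxy)phenyl]-N-methoxy-5-{3-[methoxy(methyl)amino]-3-oxopropyl}-N-methyl-2,3-dihydro-1-benzofuran-3-carboxamide | CON(C)C(=O)CCc1ccc2c(c1)[C@H](C(=O)N(C)OC)[C@@H](c1ccc(OCc3ccccc3)cc1)O2 | intermediate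
10 | 4-bromobenzene-1,3-diol | Oc1ccc(Br)c(O)c1 | starting material
11 | 2,4-bis(benzyloxy)-1-bromobenzene | Brc1ccc(OCc2ccccc2)cc1OCc1ccccc1 | intermediate
12 | 2,4-bis(benzyloxy)phenyllithium | [Li]c1ccc(OCc2ccccc2)cc1OCc1ccccc1 | intermediate
13 | [2,4-bis(benzyloxy)phenyl][(2S,3S)-2-[4-(benzyloxy)phenyl]-5-{3-[2,4-bis(benzyloxy)phenyl]-3-oxopropyl}-2,3-dihydro-1-benzofuran-3-yl]methanone | O=C(CCc1ccc2c(c1)[C@H](C(=O)c3ccc(OCc4ccccc4)cc3OCc3ccccc3)[C@@H](c3ccc(OCc4ccccc4)cc3)O2)c1ccc(OCc2ccccc2)cc1OCc1ccccc1 | intermediate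
14 | 1-(2,4-dihydroxyphenyl)-3-[(2S,3S)-3-(2,4-dihydroxybenzoyl)-2-(4-hydroxyphenyl)-2,3-dihydro-1-benzofuran-5-yl]propan-1-one | O=C(CCc1ccc2c(c1)[C@H](C(=O)c1ccc(O)cc1O)[C@@H](c1ccc(O)cc1)O2)c1ccc(O)cc1O | target

**Totals and risks**

Total step count: 9. Longest linear sequence: 8 (steps 1–6, 8, 9 from compound 1); step 7 is a one-step side branch.

Steps most likely to fail:

1. Step 4. Under base and heat the alkoxide of the β-hydroxy ester may fragment by retro-aldol cleavage, or the ester may dehydrate, before the C–O bond forms. The fallback sets out from 5 and replaces the ester by a tertiary amide before ring closure, since an amide enolate is a much poorer leaving group and its α-C–H is less acidic. AlMe3/MeNH(OMe)·HCl should convert 5 into (2S,3S)-3-[4-(benzyloxy)phenyl]-2-(2-bromo-5-chlorophenyl)-3-hydroxy-N-methoxy-N-methylpropanamide F1. The same copper-catalysed O-arylation should then give (2S,3S)-2-[4-(benzyloxy)phenyl]-5-chloro-N-methoxy-N-methyl-2,3-dihydro-1-benzofuran-3-carboxamide F2. Negishi coupling with 7 should give ethyl 3-[(2S,3S)-2-[4-(benzyloxy)phenyl]-3-[methoxy(methyl)carbamoyl]-2,3-dihydro-1-benzofuran-5-yl]propanoate F3, and a second Weinreb aminolysis of the chain ester comes back to the route at 9. Any cis isomer carried through would be corrected at the ketone stage, where C3 is again easily equilibrated.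

2. Step 3. Hydride transfer to the hindered, electron-rich ketone may be slow, or facial and syn/anti selectivity may be insufficient. The fallback sets out from 1 and builds the same centres by auxiliary control. The pivaloyl mixed anhydride of 1 with lithiated (S)-4-benzyl-1,3-oxazolidin-2-one should give (4S)-4-benzyl-3-[2-(2-bromo-5-chlorophenyl)acetyl]-1,3-oxazolidin-2-one F4. An Evans syn-aldol reaction (Bu2BOTf, i-Pr2NEt, CH2Cl2, −78 → 0 °C) with 4-(benzyloxy)benzaldehyde should give (4S)-4-benzyl-3-[(2S,3S)-3-[4-(benzyloxy)phenyl]-2-(2-bromo-5-chlorophenyl)-3-hydroxypropanoyl]-1,3-oxazolidin-2-one F5. Methanolysis with MeOMgBr in MeOH at 0 °C comes back to the route at 5.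

3. Step 8. The aryllithium may deprotonate the hindered, α-aryl C3 amide instead of adding to it, so that acylation at C3 stays incomplete. The fallback sets out from 9 and uses the more electrophilic aldehyde oxidation level. DIBAL-H (THF, −78 °C) should reduce both Weinreb amides to (2S,3S)-2-[4-(benzyloxy)phenyl]-5-(3-oxopropyl)-2,3-dihydro-1-benzofuran-3-carbaldehyde F6. Addition of 12 at −78 °C should give 1-[2,4-bis(benzyloxy)phenyl]-3-[(2S,3R)-2-[4-(benzyloxy)phenyl]-3-{[2,4-bis(benzyloxy)phenyl](hydroxy)methyl}-2,3-dihydro-1-benzofuran-5-yl]propan-1-ol F7 as a mixture of carbinol epimers. The ring centres are arranged as in 13; the C3 descriptor changes only through CIP ranking. Dess–Martin oxidation of both benzylic carbinols comes back to the route at 13.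

Further compounds
F1 | step 4 | (2S,3S)-3-[4-(benzyloxy)phenyl]-2-(2-bromo-5-chlorophenyl)-3-hydroxy-N-methoxy-N-methylpropanamide | CON(C)C(=O)[C@@H](c1cc(Cl)ccc1Br)[C@H](O)c1ccc(OCc2ccccc2)cc1
F2 | step 4 | (2S,3S)-2-[4-(benzyloxy)phenyl]-5-chloro-N-methoxy-N-methyl-2,3-dihydro-1-benzofuran-3-carboxamide | Clc1ccc2c(c1)[C@H](C(=O)N(C)OC)[C@@H](c1ccc(OCc3ccccc3)cc1)O2
F3 | step 4 | ethyl 3-[(2S,3S)-2-[4-(benzyloxy)phenyl]-3-[methoxy(methyl)carbamoyl]-2,3-dihydro-1-benzofuran-5-yl]propanoate | CCOC(=O)CCc1ccc2c(c1)[C@H](C(=O)N(C)OC)[C@@H](c1ccc(OCc3ccccc3)cc1)O2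
F4 | step 3 | (4S)-4-benzyl-3-[2-(2-bromo-5-chlorophenyl)acetyl]-1,3-oxazolidin-2-one | O=C(Cc1cc(Cl)ccc1Br)N1C(=O)OC[C@@H]1Cc1ccccc1
F5 | step 3 | (4S)-4-benzyl-3-[(2S,3S)-3-[4-(benzyloxy)phenyl]-2-(2-bromo-5-chlorophenyl)-3-hydroxypropanoyl]-1,3-oxazolidin-2-one | O=C([C@@H](c1cc(Cl)ccc1Br)[C@H](O)c1ccc(OCc2ccccc2)cc1)N1C(=O)OC[C@@H]1Cc1ccccc1
F6 | step 8 | (2S,3S)-2-[4-(benzyloxy)phenyl]-5-(3-oxopropyl)-2,3-dihydro-1-benzofuran-3-carbaldehyde | O=CCCc1ccc2c(c1)[C@H](C=O)[C@@H](c1ccc(OCc3ccccc3)cc1)O2
F7 | step 8 | 1-[2,4-bis(benzyloxy)phenyl]-3-[(2S,3R)-2-[4-(benzyloxy)phenyl]-3-{[2,4-bis(benzyloxy)phenyl](hydroxy)methyl}-2,3-dihydro-1-benzofuran-5-yl]propan-1-ol (carbinol epimers) | OC(CCc1ccc2c(c1)[C@H](C(O)c3ccc(OCc4ccccc4)cc3OCc3ccccc3)[C@@H](c3ccc(OCc4ccccc4)cc3)O2)c1ccc(OCc2ccccc2)cc1OCc1ccccc1
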